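Count what is left in the flask, not what is made, and build the flask up one process at a time.

| setting | dawn | noon | Sunday's | Thursday's |
|---|---|---|---|---|
| substrate | 0.055 M (fed, over 50 min) | 0.055 M (fed, over 50 min) | 0.055 M (fed, over 50 min) | 0.055 M (fed, over 50 min) |
| partner | 0.138 M | 0.138 M | 0.138 M | 0.138 M |
| free catalyst | 5.5 mM | 8.2 mM | 11 mM | 11 mM |
| temperature | 0 °C | 25 °C |  |  |
| remark | run made earlier; the fed solution adds 0.20 times the starting volume | run made earlier; the fed solution adds 0.20 times the starting volume | at 5 °C until 15 min, from then on at 45 °C; the fed solution adds 0.20 times the starting volume | at 5 °C throughout; the fed solution adds 0.20 times the starting volume |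
| time |  |  | 50 min | 50 min |

- dawn (time / min: target / %): 3.00: 0; 10.0: 0; 20.0: 1.5; 25.0: 2.7; 40.0: 9.4; 50.0: 13.9
- noon (time / min: target / %): 1.00: 1.5; 4.00: 0.5; 8.00: 3.9; 10.0: 6.5; 15.0: 13.9; 20.0: 19.6

(each reading ± 1 percentage point)

- which of the two ends with the higher amount of target, in percent of the substrate charged ("neither" if they lie within 2 percentage points) (Sunday's / Thursday's / neither)
- target at the end, in percent of the substrate charged, Sunday's
- target at the end, in percent of the substrate charged, Thursday's

- amounts are per litre of the starting volume; all of the dose is in the solution fed
- the numbers in the tables scatter with a standard deviation of 1 percentage point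
- percentages count the whole charge, also what has not yet gone in

Take the feed by itself first: it delivers the charge at a rate f = 0.0200 /min, so in this first picture, where substrate turns to target as it lands, the target at 50 min is 100% and nothing is left.

Now add the reaction as a pseudo-first-order loss of substrate with constant k. What has gone in and is not yet target, L, then climbs towards a standing stock f/k, where feed and loss balance, and at time t it equals f/k times one minus e to the power −kt. In the noon run at 20.0 min, 20.4% of the charge has gone in without becoming target. Reading that as the full stock gives k = 0.0980 /min, but the climb is unfinished then, and solving the whole expression gives 0.0775 /min. The dawn run is early in its climb, where the first terms of the same expression turn 13.9% at 50.0 min into k = 0.00608 /min.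

Next add catalyst and temperature. I take k as proportional to free catalyst, which neither run tests, and then noon's k per catalyst, as read from these scattered readings, stands 8.56 times dawn's. Spreading that factor evenly over the degrees gives κ = 1.70 /M/min, the rate constant of substrate loss per unit of free catalyst charged at 5 °C.

For Thursday's, k = κ times 11 mM = 0.0187 /min, so L = 65.0% and my target is 35.0%. For Sunday's, the same factor stretched to 45 °C gives k = 0.579 /min, faster than Thursday's. After the change at 15 min the climb has 20.3 time constants to finish, so L is the stock f/k = 3.45% and my target is 96.5%.

The forecast, from the same runs, names Sunday's, with 93% for Sunday's and 35% for Thursday's, holding that when hot “substrate is consumed nearly as it is fed”. My Thursday's figure matches it, and my Sunday's figure stands higher.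

The flask puts Sunday's ahead, with 89.4% against 37.0%, so in Sunday's at 50.0 min the part of the charge that is not target is 10.6%, more than the reckoned stock of 3.45%, and 4.85% of the charge stands there as substrate.

    catalyst intermediate C → spent catalyst (k = 0.00170 /s, Ea = 73.0 kJ/mol)
    catalyst intermediate B ⇌ catalyst intermediate C (K = 1.30, k = 0.0200 /s, Ea = 68.0 kJ/mol, ΔH = −79.0 kJ/mol)
    substrate + free catalyst ⇌ catalyst intermediate A (K = 280 /M, k = 0.0960 /M/s, Ea = 45.0 kJ/mol, ΔH = 13.0 kJ/mol)
    catalyst intermediate C → free catalyst + target (k = 0.0350 /s, Ea = 77.0 kJ/mol)
    partner + catalyst intermediate A → catalyst intermediate B (k = 0.0280 /M/s, Ea = 45.0 kJ/mol)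
    (constants at 5 °C)

Put κ to a neighbour of Thursday's charged with 0.019 M of free catalyst: k = 0.0322 /min, L = 49.7%, the reckoned target is 50.3%, and that flask ended at 51.3%.

All runs were computed on assumed constants.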